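**Plan**

1. Retrosynthesis: cleave the two acyl C–O bonds (O-1, O-6). Return the 6β-O / 7α-OH / 7-CH2OH array to a 6β,7β-epoxy alcohol and then to a C6=C7 enoate. Cut C4–CH2OH back to a C4 ketone. Last, cut C7a–C7 and C4a–C5, which removes a three-carbon unit (C5–C6–C7 plus the ester carbon on C7) from a pyranone.
2. Forward: the pyran ring is made first from furfuryl alcohol (Achmatowicz). The cyclopentene is then annulated onto its enone with ethyl buta-2,3-dienoate under phosphine catalysis. The C4 carbon (enol triflate, Stille), the C6/C7 oxygens (epoxidation, Payne) and the two esters follow.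
3. Enabling feature: C7a and C4a are the β- and α-carbons of an enone (C4=O) inside the six-membered ring. C5, C6, C7 and the hydroxymethyl carbon on C7 map onto the γ-, β-, α- and carboxyl carbons of an allenoate. The acetal carbon C1 sits next to C7a and steers the face.
4. Stereochemistry: C1 from a catalyst-controlled dynamic kinetic acylation of the lactol; C7a and C4a from anti addition to the C1 substituent and cis closure; C6 and C7 from a β-face Sharpless epoxidation and Payne inversion at C7; the final C1 ester by substrate control; the side-chain centre from (R)-3-methylpentanoic acid; the Z alkene from (Z)-3-iodoacrylic acid through a stereoretentive Suzuki coupling.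

Key step: step 4

Remark on names: cyclopenta[c]pyran locants are used (C1 acetal carbon, C3=C4 enol ether, C4a/C7a ring fusion, C5–C6–C7 the rest of the five-membered ring); β is the face of the ring-fusion hydrogens H-4a/H-7a.
Assumption: (R)-3-methylpentanoic acid (22) is bought as the single enantiomer.

**Route**

Step 1
Reactants: 1 furfuryl alcohol
Product: 3 6-hydroxy-2H-pyran-3(6H)-one (racemic), via enedione 2 (not isolated)
Conditions: mCPBA, CH2Cl2, 0 °C
Reagents that add atoms: 3-chloroperbenzoic acid, OOC(=O)c1cccc(Cl)c1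
Why: Achmatowicz rearrangement, in which peracid oxidation of the furan gives the ring-opened cis-enedione whose primary hydroxyl closes onto the aldehyde; the lactol centre is configurationally labile, so no stereocontrol is needed here.

Step 2
Reactants: 3 6-hydroxy-2H-pyran-3(6H)-one (racemic)
Product: 4 (2S)-5-oxo-5,6-dihydro-2H-pyran-2-yl 2-methylpropanoate
Conditions: (S)-benzotetramisole (5 mol%), (iPrCO)2O, iPr2NEt, CHCl3, 0 °C
Reagents that add atoms: 2-methylpropanoic anhydride, CC(C)C(=O)OC(=O)C(C)C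
Why: Isothiourea-catalysed dynamic kinetic acylation, in which the lactol enantiomers interconvert by ring opening under the amine base while the acyl-isothiouronium of the (S)-catalyst is expected to acylate the enantiomer that gives the (S)-ester, so the acetal centre is set by the catalyst.

Step 3
Reactants: 4 (2S)-5-oxo-5,6-dihydro-2H-pyran-2-yl 2-methylpropanoate; 5 3,4-dimethoxybenzyl alcohol
Product: 6 (6R)-6-[(3,4-dimethoxybenzyl)oxy]-2H-pyran-3(6H)-one
Conditions: Pd2(dba)3·CHCl3 (2.5 mol%), PPh3 (10 mol%), CH2Cl2, 0 °C to rt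
Reagents that add atoms: none
Why: Tsuji–Trost-type O-glycosylation, in which zerovalent palladium ionises the allylic ester anti and the alcohol attacks the π-allyl complex anti to the metal at the oxygen-bearing terminus, so the acetal centre is transferred with net retention (the descriptor becomes R only through the priority rules).

Step 4
Reactants: 6 (6R)-6-[(3,4-dimethoxybenzyl)oxy]-2H-pyran-3(6H)-one; 7 ethyl buta-2,3-dienoate
Product: 8 ethyl 1β-[(3,4-dimethoxybenzyl)oxy]-4-oxo-1,3,4,4a,5,7a-hexahydrocyclopenta[c]pyran-7-carboxylate (cis-fused, H-4a and H-7a β)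
Conditions: PPh3 (10 mol%), toluene, 110 °C
Reagents that add atoms: none
Why: PPh3 adds to the central carbon of 7 to give a zwitterionic three-carbon dipole whose ester-bearing carbon attacks C7a, the β-carbon of the enone of 6, after which the C4a enolate adds to the CH2 end of the vinylphosphonium, and proton transfer with loss of PPh3 leaves the C6=C7 enoate. The closest known reaction type is the phosphine-catalysed allenoate–enone (3+2) annulation (Lu annulation), which is established for 6-acyloxy-2H-pyran-3(6H)-ones. The cyclopentene is closed by a stepwise formal (3+2) cycloaddition in which the ring-closing bond C4a–C5 arises from a formally 5-endo-trig addition of the enolate to the vinylphosphonium. C7a is set by attack anti to the neighbouring C1 alkoxy group, and C4a is set by the ring closure, which can only join the three-carbon bridge cis across C7a–C4a. The step needs regioselectivity for the α-adduct (ester carbon on C7, next to C7a), facial selectivity and chemoselectivity for the enone; these should come from the higher nucleophilicity of the α-carbon of the unsubstituted dipole towards cyclic enones, from the acetal substituent directly beside the carbon that is attacked, and from the lack of any other electron-poor alkene in 6.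

Step 5
Reactants: 8 ethyl 1β-[(3,4-dimethoxybenzyl)oxy]-4-oxo-1,3,4,4a,5,7a-hexahydrocyclopenta[c]pyran-7-carboxylate
Product: 9 ethyl 1β-[(3,4-dimethoxybenzyl)oxy]-4-[(trifluoromethanesulfonyl)oxy]-1,4a,5,7a-tetrahydrocyclopenta[c]pyran-7-carboxylate
Conditions: LiN(SiMe3)2, THF, −78 °C; then PhNTf2, −78 to 0 °C
Reagents that add atoms: N-phenylbis(trifluoromethanesulfonimide), O=S(=O)(N(c1ccccc1)S(=O)(=O)C(F)(F)F)C(F)(F)F
Why: Enolate O-sulfonylation, in which the hindered, weakly basic amide should remove one of the two accessible C3 protons (acidified by the ring oxygen) rather than the tertiary ring-fusion proton at C4a, so the enol triflate fixes the C3=C4 double bond and leaves C4a untouched.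

Step 6
Reactants: 9 ethyl 1β-[(3,4-dimethoxybenzyl)oxy]-4-[(trifluoromethanesulfonyl)oxy]-1,4a,5,7a-tetrahydrocyclopenta[c]pyran-7-carboxylate
Product: 10 1β-[(3,4-dimethoxybenzyl)oxy]-7-(hydroxymethyl)-1,4a,5,7a-tetrahydrocyclopenta[c]pyran-4-yl trifluoromethanesulfonate
Conditions: iBu2AlH (2.5 equiv), CH2Cl2, −78 °C
Reagents that add atoms: none
Why: Ester reduction with iBu2AlH, which takes the conjugated ethyl ester 1,2 to the allylic alcohol at low temperature, where enol triflates and mixed acetals are inert.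

Step 7
Reactants: 10 1β-[(3,4-dimethoxybenzyl)oxy]-7-(hydroxymethyl)-1,4a,5,7a-tetrahydrocyclopenta[c]pyran-4-yl trifluoromethanesulfonate
Product: 11 1β-[(3,4-dimethoxybenzyl)oxy]-6β,7β-epoxy-7-(hydroxymethyl)-1,4a,5,6,7,7a-hexahydrocyclopenta[c]pyran-4-yl trifluoromethanesulfonate
Conditions: Ti(OiPr)4 (10 mol%), diethyl L-(+)-tartrate (12 mol%), tBuOOH, 4 Å MS, CH2Cl2, −20 °C
Reagents that add atoms: tert-butyl hydroperoxide, CC(C)(C)OO
Why: Sharpless asymmetric epoxidation, in which the titanium tartrate uses the hydroxymethyl group to deliver oxygen only to C6=C7 (the triflyloxy enol ether is electron-poor and has no directing group), and L-(+)-tartrate places it on the face from which CH2OH → C6 → C7a run clockwise around C7, here the β face, which is also the convex face of the cis-fused bicycle, so catalyst and substrate control agree.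

Step 8
Reactants: 11 1β-[(3,4-dimethoxybenzyl)oxy]-6β,7β-epoxy-7-(hydroxymethyl)-1,4a,5,6,7,7a-hexahydrocyclopenta[c]pyran-4-yl trifluoromethanesulfonate; 12 (tributylstannyl)methanol
Product: 13 {1β-[(3,4-dimethoxybenzyl)oxy]-6β,7β-epoxy-1,4a,5,6,7,7a-hexahydrocyclopenta[c]pyran-4,7-diyl}dimethanol
Conditions: Pd(PPh3)4 (10 mol%), LiCl, 1,4-dioxane, 90 °C
Reagents that add atoms: none
Why: Stille coupling, in which oxidative addition of the enol triflate to zerovalent palladium, chloride-assisted transfer of the hydroxymethyl group from tin and reductive elimination install the C4 carbon as the free alcohol under neutral conditions that epoxides and acetals normally tolerate.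

Step 9
Reactants: 13 {1β-[(3,4-dimethoxybenzyl)oxy]-6β,7β-epoxy-1,4a,5,6,7,7a-hexahydrocyclopenta[c]pyran-4,7-diyl}dimethanol
Product: 15 1β-[(3,4-dimethoxybenzyl)oxy]-4,7-bis(hydroxymethyl)-1,4a,5,6,7,7a-hexahydrocyclopenta[c]pyran-6β,7α-diol, via spiro-epoxide 14 (not isolated)
Conditions: NaOH (0.5 M aq), tBuOH, 70 °C
Reagents that add atoms: water, O
Why: Payne rearrangement followed by hydroxide opening, in which the alkoxide of the C7 hydroxymethyl group attacks C7 from the α face with inversion to give the spiro-epoxide and free the 6β-alkoxide, and hydroxide then opens the new epoxide at its unhindered CH2, so C7 ends with α-OH and β-CH2OH while C6 keeps its β oxygen.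

Step 10
Reactants: 15 1β-[(3,4-dimethoxybenzyl)oxy]-4,7-bis(hydroxymethyl)-1,4a,5,6,7,7a-hexahydrocyclopenta[c]pyran-6β,7α-diol
Product: 16 4,7-bis({[tert-butyl(dimethyl)silyl]oxy}methyl)-1β-[(3,4-dimethoxybenzyl)oxy]-1,4a,5,6,7,7a-hexahydrocyclopenta[c]pyran-6β,7α-diol
Conditions: TBSCl (2.2 equiv), imidazole, DMF, 0 °C
Reagents that add atoms: tert-butyldimethylsilyl chloride, CC(C)(C)[Si](C)(C)Cl
Why: Selective silylation, since the two primary hydroxyls react with TBSCl/imidazole far faster than the hindered secondary C6 hydroxyl and the tertiary C7 hydroxyl.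

Step 11
Reactants: 16 4,7-bis({[tert-butyl(dimethyl)silyl]oxy}methyl)-1β-[(3,4-dimethoxybenzyl)oxy]-1,4a,5,6,7,7a-hexahydrocyclopenta[c]pyran-6β,7α-diol; 17 (2Z)-3-iodoprop-2-enoic acid
Product: 18 4,7-bis({[tert-butyl(dimethyl)silyl]oxy}methyl)-1β-[(3,4-dimethoxybenzyl)oxy]-7α-hydroxy-1,4a,5,6,7,7a-hexahydrocyclopenta[c]pyran-6β-yl (2Z)-3-iodoprop-2-enoate
Conditions: iPrN=C=NiPr, DMAP (cat.), CH2Cl2, 0 °C
Reagents that add atoms: none
Why: Steglich esterification, in which the carbodiimide-activated acid acylates the only reactive hydroxyl (C6; the tertiary C7–OH is inert), and low temperature with little DMAP should keep the Z geometry of the iodoacrylate.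

Step 12
Reactants: 18 4,7-bis({[tert-butyl(dimethyl)silyl]oxy}methyl)-1β-[(3,4-dimethoxybenzyl)oxy]-7α-hydroxy-1,4a,5,6,7,7a-hexahydrocyclopenta[c]pyran-6β-yl (2Z)-3-iodoprop-2-enoate; 19 [4-(tert-butyldimethylsilyloxy)phenyl]boronic acid
Product: 20 4,7-bis({[tert-butyl(dimethyl)silyl]oxy}methyl)-1β-[(3,4-dimethoxybenzyl)oxy]-7α-hydroxy-1,4a,5,6,7,7a-hexahydrocyclopenta[c]pyran-6β-yl (2Z)-3-[4-(tert-butyldimethylsilyloxy)phenyl]prop-2-enoate
Conditions: Pd(PPh3)4 (5 mol%), Ag2O, THF, rt, dark
Reagents that add atoms: none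
Why: Suzuki–Miyaura coupling, in which oxidative addition of the vinyl iodide, Ag2O-promoted transmetalation and reductive elimination all proceed with retention, so the Z-cinnamate forms directly under conditions free of aqueous base that spare the aryl silyl ether.

Step 13
Reactants: 20 4,7-bis({[tert-butyl(dimethyl)silyl]oxy}methyl)-1β-[(3,4-dimethoxybenzyl)oxy]-7α-hydroxy-1,4a,5,6,7,7a-hexahydrocyclopenta[c]pyran-6β-yl (2Z)-3-[4-(tert-butyldimethylsilyloxy)phenyl]prop-2-enoate
Product: 21 4,7-bis({[tert-butyl(dimethyl)silyl]oxy}methyl)-1β,7α-dihydroxy-1,4a,5,6,7,7a-hexahydrocyclopenta[c]pyran-6β-yl (2Z)-3-[4-(tert-butyldimethylsilyloxy)phenyl]prop-2-enoate (lactol, drawn as the 1β-OH anomer)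
Conditions: DDQ, CH2Cl2/pH 7 buffer, 0 °C
Reagents that add atoms: none
Why: Oxidative cleavage of the dimethoxybenzyl acetal, in which DDQ abstracts hydride from the very electron-rich benzylic position (faster than it attacks an enol ether carrying an allylic silyl ether, as with glycals) and water turns the oxocarbenium ion into the aldehyde and the C1 hemiacetal.

Step 14
Reactants: 21 4,7-bis({[tert-butyl(dimethyl)silyl]oxy}methyl)-1β,7α-dihydroxy-1,4a,5,6,7,7a-hexahydrocyclopenta[c]pyran-6β-yl (2Z)-3-[4-(tert-butyldimethylsilyloxy)phenyl]prop-2-enoate; 22 (3R)-3-methylpentanoic acid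
Product: 23 4,7-bis({[tert-butyl(dimethyl)silyl]oxy}methyl)-6β-({(2Z)-3-[4-(tert-butyldimethylsilyloxy)phenyl]prop-2-enoyl}oxy)-7α-hydroxy-1,4a,5,6,7,7a-hexahydrocyclopenta[c]pyran-1β-yl (3R)-3-methylpentanoate
Conditions: DCC, DMAP (cat.), CH2Cl2, 0 °C
Reagents that add atoms: none
Why: Steglich esterification of the hemiacetal, in which the anomers interconvert and acylation is expected to give the 1β-ester, whose acyloxy group is axial (anomeric effect) and trans to the C7a–C7 bond as in acylated iridoid aglycones, while the tertiary alcohol does not react.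

Step 15
Reactants: 23 4,7-bis({[tert-butyl(dimethyl)silyl]oxy}methyl)-6β-({(2Z)-3-[4-(tert-butyldimethylsilyloxy)phenyl]prop-2-enoyl}oxy)-7α-hydroxy-1,4a,5,6,7,7a-hexahydrocyclopenta[c]pyran-1β-yl (3R)-3-methylpentanoate
Product: 24 (1S,4aS,6S,7R,7aS)-7-hydroxy-4,7-bis(hydroxymethyl)-6-{[(2Z)-3-(4-hydroxyphenyl)prop-2-enoyl]oxy}-1,4a,5,6,7,7a-hexahydrocyclopenta[c]pyran-1-yl (3R)-3-methylpentanoate
Conditions: Bu4NF, AcOH (1:1), THF, 0 °C to rt, dark
Reagents that add atoms: none
Why: Fluoride-mediated desilylation, in which acetic-acid-buffered Bu4NF should remove the aryl and the two primary silyl ethers without base-induced acyl migration, cleavage of the acyl acetal or Z/E isomerisation.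

**Compound list**

1 | furfuryl alcohol (furan-2-ylmethanol) | OCc1ccco1 | starting material
2 | (2Z)-5-hydroxy-4-oxopent-2-enal (not isolated) | O=C/C=C\C(=O)CO | intermediate
3 | 6-hydroxy-2H-pyran-3(6H)-one (racemic, labile lactol) | OC1OCC(=O)C=C1 | intermediate
4 | (2S)-5-oxo-5,6-dihydro-2H-pyran-2-yl 2-methylpropanoate | CC(C)C(=O)O[C@@H]1OCC(=O)C=C1 | intermediate
5 | 3,4-dimethoxybenzyl alcohol | COc1ccc(CO)cc1OC | starting material
6 | (6R)-6-[(3,4-dimethoxybenzyl)oxy]-2H-pyran-3(6H)-one | COc1ccc(CO[C@@H]2OCC(=O)C=C2)cc1OC | intermediate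
7 | ethyl buta-2,3-dienoate | C=C=CC(=O)OCC | starting material
8 | ethyl 1β-[(3,4-dimethoxybenzyl)oxy]-4-oxo-1,3,4,4a,5,7a-hexahydrocyclopenta[c]pyran-7-carboxylate (cis-fused, H-4a and H-7a β) | COc1ccc(CO[C@@H]2OCC(=O)[C@H]3CC=C(C(=O)OCC)[C@@H]23)cc1OC | intermediate
9 | ethyl 1β-[(3,4-dimethoxybenzyl)oxy]-4-[(trifluoromethanesulfonyl)oxy]-1,4a,5,7a-tetrahydrocyclopenta[c]pyran-7-carboxylate | COc1ccc(CO[C@@H]2OC=C(OS(=O)(=O)C(F)(F)F)[C@H]3CC=C(C(=O)OCC)[C@@H]23)cc1OC | intermediate
10 | 1β-[(3,4-dimethoxybenzyl)oxy]-7-(hydroxymethyl)-1,4a,5,7a-tetrahydrocyclopenta[c]pyran-4-yl trifluoromethanesulfonate | COc1ccc(CO[C@@H]2OC=C(OS(=O)(=O)C(F)(F)F)[C@H]3CC=C(CO)[C@@H]23)cc1OC | intermediate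
11 | 1β-[(3,4-dimethoxybenzyl)oxy]-6β,7β-epoxy-7-(hydroxymethyl)-1,4a,5,6,7,7a-hexahydrocyclopenta[c]pyran-4-yl trifluoromethanesulfonate | COc1ccc(CO[C@@H]2OC=C(OS(=O)(=O)C(F)(F)F)[C@H]3C[C@@H]4O[C@]4(CO)[C@@H]23)cc1OC | intermediate
12 | (tributylstannyl)methanol | CCCC[Sn](CCCC)(CCCC)CO | starting material
13 | {1β-[(3,4-dimethoxybenzyl)oxy]-6β,7β-epoxy-1,4a,5,6,7,7a-hexahydrocyclopenta[c]pyran-4,7-diyl}dimethanol | COc1ccc(CO[C@@H]2OC=C(CO)[C@H]3C[C@@H]4O[C@]4(CO)[C@@H]23)cc1OC | intermediate
14 | 1β-[(3,4-dimethoxybenzyl)oxy]-4-(hydroxymethyl)-1,4a,5,6-tetrahydro-7aH-spiro[cyclopenta[c]pyran-7,2'-oxiran]-6β-ol, oxirane oxygen on the α face (not isolated) | COc1ccc(CO[C@@H]2OC=C(CO)[C@H]3C[C@H](O)[C@]4(CO4)[C@@H]23)cc1OC | intermediate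
15 | 1β-[(3,4-dimethoxybenzyl)oxy]-4,7-bis(hydroxymethyl)-1,4a,5,6,7,7a-hexahydrocyclopenta[c]pyran-6β,7α-diol | COc1ccc(CO[C@@H]2OC=C(CO)[C@H]3C[C@H](O)[C@](O)(CO)[C@@H]23)cc1OC | intermediate
16 | 4,7-bis({[tert-butyl(dimethyl)silyl]oxy}methyl)-1β-[(3,4-dimethoxybenzyl)oxy]-1,4a,5,6,7,7a-hexahydrocyclopenta[c]pyran-6β,7α-diol | COc1ccc(CO[C@@H]2OC=C(CO[Si](C)(C)C(C)(C)C)[C@H]3C[C@H](O)[C@](O)(CO[Si](C)(C)C(C)(C)C)[C@@H]23)cc1OC | intermediate
17 | (2Z)-3-iodoprop-2-enoic acid | OC(=O)/C=C\I | starting material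
18 | 6β-[(2Z)-3-iodoprop-2-enoyl] ester of 16 (7α-OH free) | COc1ccc(CO[C@@H]2OC=C(CO[Si](C)(C)C(C)(C)C)[C@H]3C[C@H](OC(=O)/C=C\I)[C@](O)(CO[Si](C)(C)C(C)(C)C)[C@@H]23)cc1OC | intermediate
19 | [4-(tert-butyldimethylsilyloxy)phenyl]boronic acid | OB(O)c1ccc(O[Si](C)(C)C(C)(C)C)cc1 | starting material
20 | 6β-{(2Z)-3-[4-(tert-butyldimethylsilyloxy)phenyl]prop-2-enoyl} ester of 16 | COc1ccc(CO[C@@H]2OC=C(CO[Si](C)(C)C(C)(C)C)[C@H]3C[C@H](OC(=O)/C=C\c4ccc(O[Si](C)(C)C(C)(C)C)cc4)[C@](O)(CO[Si](C)(C)C(C)(C)C)[C@@H]23)cc1OC | intermediate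
21 | lactol: 20 with 1β-OH in place of the dimethoxybenzyloxy group (anomers equilibrate) | O[C@@H]1OC=C(CO[Si](C)(C)C(C)(C)C)[C@H]2C[C@H](OC(=O)/C=C\c3ccc(O[Si](C)(C)C(C)(C)C)cc3)[C@](O)(CO[Si](C)(C)C(C)(C)C)[C@@H]12 | intermediate
22 | (3R)-3-methylpentanoic acid | CC[C@@H](C)CC(=O)O | starting material
23 | 1β-[(3R)-3-methylpentanoyl] ester of 21 (tris-silyl ether of the target) | CC[C@@H](C)CC(=O)O[C@@H]1OC=C(CO[Si](C)(C)C(C)(C)C)[C@H]2C[C@H](OC(=O)/C=C\c3ccc(O[Si](C)(C)C(C)(C)C)cc3)[C@](O)(CO[Si](C)(C)C(C)(C)C)[C@@H]12 | intermediate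
24 | (1S,4aS,6S,7R,7aS)-7-hydroxy-4,7-bis(hydroxymethyl)-6-{[(2Z)-3-(4-hydroxyphenyl)prop-2-enoyl]oxy}-1,4a,5,6,7,7a-hexahydrocyclopenta[c]pyran-1-yl (3R)-3-methylpentanoate | CC[C@@H](C)CC(=O)O[C@@H]1OC=C(CO)[C@H]2C[C@H](OC(=O)/C=C\c3ccc(O)cc3)[C@](O)(CO)[C@@H]12 | target

**Totals and risks**

Total step count: 15. Longest linear sequence: 15 steps (1 to 24).

Steps most likely to fail:

1. Step 5. Enolisation may take place at the ring-fusion carbon C4a instead of C3, which would give the wrong enol triflate and erase the C4a stereocentre. The fallback sets out from 8 and separates enolisation from sulfonylation. Soft enolisation (Me3SiOTf, Et3N, CH2Cl2, 0 °C) O-silylates the ketone first, and the amine then removes the more acidic C3 proton next to the ring oxygen, giving the trimethylsilyl enol ether F1. This is converted with CsF and PhNTf2 in DME at rt into the enol triflate, and the route is rejoined at 9.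

2. Step 8. Transfer of the hydroxymethyl group from tin may be slow, and at the temperature it needs the epoxide may be opened by chloride or the triflate lost by protonation. The fallback sets out from 11 and introduces the carbon by carbonylation and reduction instead. Methoxycarbonylation (Pd(OAc)2, PPh3, CO 1 atm, MeOH, Et3N, DMF, rt) should give the methyl ester F2, a vinylogous carbonate. Reduction with iBu2AlH in CH2Cl2 at −78 °C then gives the epoxy diol, and the route is rejoined at 13.

3. Step 9. Hydroxide may attack the 6,7-epoxide directly at C6 before the Payne shift, or the enol-ether diol may degrade in hot alkali. The fallback sets out from 13 and delivers the C7 oxygen through a tether under mild base. With CO2 (1 atm) and Cs2CO3 in DMF at 50 °C the hemicarbonate of the C7 hydroxymethyl group should open the epoxide at C7 with inversion (5-exo), giving the cyclic carbonate F3. Methanolysis (K2CO3, MeOH, 0 °C) frees the tetraol, and the route is rejoined at 15.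

**Further compounds**

F1 | step 5 | ethyl 1β-[(3,4-dimethoxybenzyl)oxy]-4-[(trimethylsilyl)oxy]-1,4a,5,7a-tetrahydrocyclopenta[c]pyran-7-carboxylate | COc1ccc(CO[C@@H]2OC=C(O[Si](C)(C)C)[C@H]3CC=C(C(=O)OCC)[C@@H]23)cc1OC
F2 | step 8 | methyl 1β-[(3,4-dimethoxybenzyl)oxy]-6β,7β-epoxy-7-(hydroxymethyl)-1,4a,5,6,7,7a-hexahydrocyclopenta[c]pyran-4-carboxylate | COc1ccc(CO[C@@H]2OC=C(C(=O)OC)[C@H]3C[C@@H]4O[C@]4(CO)[C@@H]23)cc1OC
F3 | step 9 | cyclic carbonate of 15 across the 7α-oxygen and the oxygen of the C7 hydroxymethyl group (spiro-1,3-dioxolan-2-one at C7; 6β-OH and C4-CH2OH free) | COc1ccc(CO[C@@H]2OC=C(CO)[C@H]3C[C@H](O)[C@]4(COC(=O)O4)[C@@H]23)cc1OC
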